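The numbers in the tables are calculated from invented constants; noise was put on by code.

**Two runs.** The north-east run has lost 41.6% of its electrophile after 12.0 min, and the south run has lost 59.6% after 12.0 min. Both runs have equal charges of electrophile and solid base and differ in c(nucleophile). The question counts what has gone from electrophile, so I read that and not the target.

| setting | north-east | south | spring | dusk | noon |
|---|---|---|---|---|---|
| electrophile | 0.050 M | 0.050 M | 0.050 M | 0.050 M | 0.050 M |
| nucleophile | 0.078 M | 0.32 M | 0.100 M | 0.200 M | 0.400 M |
| solid base | 0.040 M | 0.040 M | 0.0400 M | 0.0400 M | 0.0400 M |
| remark | run made earlier | run made earlier |  |  |  |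
| time |  |  | 12 min | 12 min | 12 min |

| run | time / min | electrophile / % | target / % |
|---|---|---|---|
| north-east | 1.50 | 88.8 | 6.2 |
| north-east | 3.00 | 80.7 | 11.1 |
| north-east | 5.00 | 72.0 | 15.0 |
| north-east | 6.00 | 70.0 | 17.3 |
| north-east | 8.00 | 64.3 | 19.4 |
| north-east | 10.0 | 61.4 | 20.9 |
| north-east | 12.0 | 58.4 | 22.7 |
| south | 0.667 | 87.1 | 9.8 |
| south | 2.00 | 70.4 | 23.8 |
| south | 3.00 | 63.9 | 28.7 |
| south | 5.00 | 54.5 | 36.3 |
| south | 8.00 | 45.9 | 41.3 |
| south | 10.0 | 42.9 | 44.6 |
| south | 12.0 | 40.4 | 47.1 |

(scatter of a reading: 0.5 percentage points)

1. part of the electrophile that has reacted at the end, spring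
2. part of the electrophile that has reacted at the end, dusk
3. part of the electrophile that has reacted at the end, noon
4. what raising the concentration of nucleophile from its lowest to its highest value here does to the part of the electrophile that has reacted (changes below 5 percentage points count as none) (no change / it rises / it falls)

- solid, in amounts per volume of the solution: solid base
- at the start none of the solid base is in solution
- what has gone from electrophile into another species counts as reacted, even if it can come back

**Conversion order.** I go to logarithms. Between the two runs c(nucleophile) grows by a factor 4.10, but the reacted part grows by a factor of 1.43, which is less. The quotient of their logarithms, 0.255, is my conversion order: the change in log(reacted part) per change in log c(nucleophile), at fixed time and fixed other charges. It is a slope of conversion at one fixed time, read from readings, and not an order of the rate. Doubling c(nucleophile) then multiplies the reacted part by 1.19.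

**My reckoning.** Going along this line from the north-east run, I get 44.3% for spring, 52.9% for dusk and 63.1% for noon. Noon is an extrapolation, since its c(nucleophile) is higher than the south run's. The step from spring to noon is 19 percentage points, more than the 5 points that counts as a change, so I say the reacted part rises.

**The forecast.** It gives 44.5%, 54.5% and 62%, and its trend is: it rises. Its ground: “Scaling time by this order, each new run reads off a known curve at an equivalent time”. My dusk figure is lower than its figure, and my noon figure is higher.

**The result.** The flasks give 44.2% for spring, 53.5% for dusk and 62.6% for noon; the trend is it rises, by 18 points. Just after the start of spring, nucleophile goes into homo dimer at 5.1 times the rate at which it goes into target. Starting from spring's computed value, the conversion order gives 52.8% for dusk, where the flask gives 53.5%.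

    electrophile + nucleophile → acid set free + target (k = 0.660 M⁻¹ min⁻¹)
    nucleophile + acid set free ⇌ protonated nucleophile, settled at all times (K = 710 M⁻¹)
    acid set free + free base ⇌ salt of the base (K = 1000 M⁻¹, k = 20.0 M⁻¹ min⁻¹)
    electrophile ⇌ dormant form (K = 0.340, k = 0.0400 min⁻¹)
    solid base ⇌ free base, rate k5*(cs5 - [free base]) while solid is left; crystals form when [free base] > cs5 (solubility = 20.0 mM, k = 0.0830 min⁻¹)
    2 nucleophile → homo dimer (k = 0.840 M⁻¹ min⁻¹)

**A neighbour.** Take spring with 0.40 M of nucleophile. From spring's 44.2%, the conversion order gives 63.0%. The computed flask gives 62.6%.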